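The meeting opened on the target: at 8.00 h it read 70.2% in oak, 69.8% in ash and 70.3% in maple. The chair asked whether scavenger matters for the flasks green, violet and red.

| flask | starting material | reagent | scavenger | initiator | remark | time |
|---|---|---|---|---|---|---|
| oak | 0.80 M (fed, over 1.5 h) | 1.6 M | 0.47 M | 40 mM | run made earlier; the fed solution adds 0.10 times the starting volume |  |
| ash | 0.80 M (fed, over 1.5 h) | 1.6 M | 0.61 M | 40 mM | run made earlier; the fed solution adds 0.10 times the starting volume |  |
| maple | 0.80 M (fed, over 1.5 h) | 1.6 M | 0.64 M | 40 mM | run made earlier; the fed solution adds 0.10 times the starting volume |  |
| green | 0.80 M (fed, over 1.5 h) | 1.60 M | 0.400 M | 40 mM | the fed solution adds 0.10 times the starting volume | 8.0 h |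
| violet | 0.80 M (fed, over 1.5 h) | 1.60 M | 0.600 M | 40 mM | the fed solution adds 0.10 times the starting volume | 8.0 h |
| red | 0.80 M (fed, over 1.5 h) | 1.60 M | 0.900 M | 40 mM | the fed solution adds 0.10 times the starting volume | 8.0 h |

- oak (time / h: starting material / %, target / %): 0.667: 32.5, 10.7; 1.33: 65.2, 21.9; 3.00: 53.7, 42.6; 8.00: 22.5, 70.2
- ash (time / h: starting material / %, target / %): 2.00: 64.5, 31.7; 4.00: 43.8, 52.1; 6.00: 30.8, 63.7; 8.00: 23.1, 69.8
- maple (time / h: starting material / %, target / %): 1.00: 48.9, 16.6; 3.00: 53.1, 43.1; 5.00: 35.9, 59.1; 8.00: 22.7, 70.3

(each reading ± 0.5 percentage points)

- charges are per starting volume, the dose included; the dosed solution carries all of it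
- the numbers in the tables scatter with a standard deviation of 0.5 percentage points
- percentages count the whole charge, also what has not yet gone in

- part of the starting material that has reacted at the end, green
- part of the starting material that has reacted at the end, violet
- part of the starting material that has reacted at the end, red
- what raising the concentration of scavenger from its lowest to its highest value here does to the part of the starting material that has reacted (changes below 5 percentage points count as none) (no change / it rises / it falls)

The analyst proposed one number. Let L be the natural logarithm of the charge over the starting material left at the last reading. Oak gives L = 1.49 and maple gives 1.48. The analyst then defined the scavenger order n, the reaction order as read from two runs: the logarithm of the ratio of their L over the logarithm of the ratio of their scavenger charges. Oak and maple give n = −0.0193. The analyst noted that the two remainders differ by 0.2 percentage points, against a scatter of 0.5 points, and so read n as zero within the readings.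

The analyst then scaled oak's L by the scavenger ratio to the power n. That reckoning gave 77.6% reacted for green and 77.1% for red. The gap is 0.50 points, against the 5 points that counts as a change.

The forecast put 77%, 77% and 77%, with no change. Its maker held that “neither scavenger level nor its exhaustion seems to affect the rate over this range”. The analyst's green figure differs from the forecast's by 0.6 points.

The flasks gave 77.2% for green, 77.1% for violet and 77.1% for red. The trend is no change, at −0.13 points.

    2 second chain carrier → ended chains A (k = 2.50 × 10⁶ /M/s)
    starting material + second chain carrier → released group + first chain carrier (k = 821 /M/s)
    2 first chain carrier → ended chains B (k = 1.10 × 10⁸ /M/s)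
    starting material + initiating radical → capped initiator + first chain carrier (k = 7320 /M/s)
    released group → by-product carried off (k = 2.10 × 10⁻⁴ /s)
    initiator → 2 initiating radical (k = 4.42 × 10⁻⁵ /s)
    reagent + first chain carrier ⇌ target + second chain carrier (K = 0.530, k = 277 /M/s)
    scavenger + released group → scavenged by-product (k = 0.00646 /M/s)
    starting material + released group ⇌ idle adduct, settled at all times (K = 0.500 /M)

Green kept 2.1% of its scavenger and red kept 42%. Between these two flasks the same reckoning gives n = −0.00492. The neighbour is red with 0.068 M of initiator in place of 40 mM. It reached 87.8% reacted, so L went from 1.47 to 2.10. Read the same way, the initiator order is 0.672.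

Readings and results are calculated with constants of no real substance, and the scatter is random.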